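**Plan**
1. The target is methyl (13S)-6β-acetoxy-8α-hydroxylabdan-15-oate. The late cuts are C8–OH (hydration of C7=C8), the acetate, C6–H (back to a 6-ketone) and C11–C12 (Wittig), which leaves a drimane-type C11 aldehyde and a C12–C16 ylide.
2. The decalin is then cut across C5–C10 and C8–C9 at once: an intramolecular Diels–Alder reaction of an acyclic trienoyl imide, so rings A and B arise together in step 5.
3. Enabling feature: the ring-fusion bond C5–C10 lies between C6, which carries oxygen (so C5=C6–C7=C8 can be a 2-siloxy diene), and C9, whose substituent C11 can be a carbonyl that activates C9=C10. C1–C4, with the gem-dimethyl C4, is the tether.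
4. The triene is cut at C4–C5 (tert-alkylation of a silyl dienol ether) to (E)-geranic acid (C1–C4, C9–C11, C18–C20) and pent-3-en-2-one (C5–C8, C17).
5. Forward order: acyl imide, C4–C5 alkylation, siloxy diene, cycloaddition, side chain (C11–C12), then the ring B oxidation pattern (enone, 6β-OAc, 8α-OH).
6. Stereochemistry: C5, C9 and C10 come from the oxazolidinone-controlled endo cycloaddition; C6 and C8 from attack on the α face of ring B, away from the axial C10 and C4 methyl groups; C13 from (S)-3-methylglutaric acid monomethyl ester.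

Key step: step 5

Remark: labdane numbering is used throughout (C17 on C8, C18/C19 on C4, C20 on C10; β is the face of C20), and (E)-geranic acid and (S)-3-methylglutaric acid monomethyl ester are assumed to be commercial, isomerically pure materials.

Step 1
Reactants: 1 (E)-geranic acid; 2 (S)-4-benzyl-1,3-oxazolidin-2-one
Product: 4 (S)-4-benzyl-3-[(2E)-3,7-dimethylocta-2,6-dienoyl]-1,3-oxazolidin-2-one, via geranic pivalic anhydride 3 (not isolated)
Conditions: PivCl, Et3N, THF, −20 °C; then 2, LiCl, −20 °C → rt
Reagents that add atoms: none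
Why: N-acylation of the oxazolidinone through the mixed pivalic anhydride (LiCl/Et3N protocol) should occur at the unhindered geranoyl carbonyl without isomerising the (2E) double bond.

Step 2
Reactants: 5 (E)-pent-3-en-2-one
Product: 6 (3E)-2-(trimethylsilyloxy)penta-1,3-diene
Conditions: TMSOTf, Et3N, Et2O, 0 °C
Reagents that add atoms: trimethylsilyl trifluoromethanesulfonate, C[Si](C)(C)OS(=O)(=O)C(F)(F)F
Why: Soft enolisation of the enone at its α′-methyl group (silyl enol ether formation) should give the cross-conjugated silyl dienol ether.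

Step 3
Reactants: 4 (S)-4-benzyl-3-[(2E)-3,7-dimethylocta-2,6-dienoyl]-1,3-oxazolidin-2-one; 6 (3E)-2-(trimethylsilyloxy)penta-1,3-diene
Product: 8 (S)-4-benzyl-3-[(2E,10E)-3,7,7-trimethyl-9-oxododeca-2,10-dienoyl]-1,3-oxazolidin-2-one, via tertiary chloride 7 (not isolated)
Conditions: HCl (g), CH2Cl2, −20 °C, then N2 purge; 6, TiCl4 (2.2 equiv), CH2Cl2, −78 °C
Reagents that add atoms: none
Why: Markovnikov hydrochlorination of the isolated trisubstituted alkene (the conjugated C9=C10 bond is inert) should give the tertiary chloride, whose TiCl4-generated cation is captured at the terminal CH2 of the silyl dienol ether in an SN1 α-tert-alkylation of a silyl enol ether, forming C4–C5 and the gem-dimethyl quaternary carbon faster than the electron-poor enoyl alkene can cyclise onto the cation.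

Step 4
Reactants: 8 (S)-4-benzyl-3-[(2E,10E)-3,7,7-trimethyl-9-oxododeca-2,10-dienoyl]-1,3-oxazolidin-2-one
Product: 9 (S)-4-benzyl-3-[(2E,8Z,10E)-9-(tert-butyldimethylsilyloxy)-3,7,7-trimethyldodeca-2,8,10-trienoyl]-1,3-oxazolidin-2-one
Conditions: TBSOTf, Et3N, CH2Cl2, −78 → 0 °C
Reagents that add atoms: tert-butyldimethylsilyl trifluoromethanesulfonate, CC(C)(C)[Si](C)(C)OS(=O)(=O)C(F)(F)F
Why: Soft enolisation of the enone (silyl enol ether formation) should remove the α′ proton at C5 in preference to the vinylogous γ proton at C17 and place the bulky C4 group cis to oxygen, giving the (Z)-enol ether in which C4 sits on the outside of the 2-siloxy diene.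

Step 5
Reactants: 9 (S)-4-benzyl-3-[(2E,8Z,10E)-9-(tert-butyldimethylsilyloxy)-3,7,7-trimethyldodeca-2,8,10-trienoyl]-1,3-oxazolidin-2-one
Product: 10 (S)-4-benzyl-3-[6-(tert-butyldimethylsilyloxy)drim-6-en-11-oyl]-1,3-oxazolidin-2-one (trans-decalin; 5α-H; 8β-CH3; 9β-acyl; 10β-CH3)
Conditions: Me2AlCl (1.5 equiv), CH2Cl2, −30 → 0 °C
Reagents that add atoms: none
Why: The Me2AlCl-chelated, s-cis N-enoyl oxazolidinone (C9=C10–C11=O) is a lowered-LUMO dienophile and the silyl dienol ether C5=C6(OTBS)–C7=C8 an electron-rich diene whose nucleophilic terminus C5 is matched with the β-carbon C10, so a concerted but asynchronous intramolecular Diels–Alder reaction should form C5–C10 and C8–C9 in one event; the closest known reaction type is the Lewis acid-promoted intramolecular Diels–Alder reaction of chiral undeca-2,8,10-trienoyl oxazolidinones. Ring B closes as the six-membered ring of the [4+2] transition state, and ring A closes at the same time through the C5–C10 bond (6-exo-trig with respect to C9=C10) with the C1–C4 tether in a chair and the C4 gem-dimethyl group favouring the folded conformer (Thorpe–Ingold effect). C9 and C10 are set relative to each other by suprafacial addition to the (E)-enoyl unit (C11 and C20 cis), C5 relative to C10 by the endo transition state with C4 on the outside of the (Z)-enol ether (trans ring fusion), and C8 by the (E)-propenyl terminus (8β-CH3, erased in step 12). The absolute sense comes from the benzyl group of the auxiliary, which covers the C9 Re face of the aluminium chelate so that the diene adds to the Si face. The step needs endo over exo selectivity, a single π-face and ring closure in preference to a plain Mukaiyama–Michael addition or loss of the silyl group; the two-point chelation of aluminium, the fixed four-carbon tether and the robust TBS enol ether are expected to secure these.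

Step 6
Reactants: 10 (S)-4-benzyl-3-[6-(tert-butyldimethylsilyloxy)drim-6-en-11-oyl]-1,3-oxazolidin-2-one
Product: 11 6-(tert-butyldimethylsilyloxy)drim-6-en-11-ol (5α-H; 8β-CH3; 9β-CH2OH; 10β-CH3)
Conditions: LiBH4, MeOH (2 equiv), THF, 0 °C → rt
Reagents that add atoms: none
Why: Reductive cleavage of the N-acyl oxazolidinone by LiBH4 should give the primary alcohol and return the auxiliary, the silyl enol ether being inert to borohydride.

Step 7
Reactants: 11 6-(tert-butyldimethylsilyloxy)drim-6-en-11-ol
Product: 12 6-(tert-butyldimethylsilyloxy)drim-6-en-11-al (5α-H; 8β-CH3; 9β-CHO; 10β-CH3)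
Conditions: Pr4N[RuO4] (cat.), NMO, 4 Å molecular sieves, CH2Cl2, rt
Reagents that add atoms: none
Why: The Ley–Griffith oxidation is neutral and stops at the aldehyde, so the enol ether and the equatorial (more stable) C9 configuration should survive.

Step 8
Reactants: 13 (3S)-5-methoxy-3-methyl-5-oxopentanoic acid [(S)-3-methylglutaric acid monomethyl ester]
Product: 14 methyl (3R)-4-bromo-3-methylbutanoate
Conditions: HgO, Br2, CCl4, 75 °C, dark
Reagents that add atoms: bromine, BrBr
Why: The Hunsdiecker reaction (Cristol–Firth modification) replaces CO2H by Br through an acyl hypobromite and a primary radical on the carbon next to the stereocenter, which is therefore untouched (the descriptor changes only because the priorities change).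

Step 9
Reactants: 14 methyl (3R)-4-bromo-3-methylbutanoate
Product: 15 [(2R)-4-methoxy-2-methyl-4-oxobutyl]triphenylphosphonium bromide
Conditions: PPh3, MeCN, 85 °C
Reagents that add atoms: triphenylphosphine, c1ccc(cc1)P(c1ccccc1)c1ccccc1
Why: SN2 quaternisation of triphenylphosphine by the primary bromide should give the phosphonium salt.

Step 10
Reactants: 12 6-(tert-butyldimethylsilyloxy)drim-6-en-11-al; 15 [(2R)-4-methoxy-2-methyl-4-oxobutyl]triphenylphosphonium bromide
Product: 17 methyl (11Z,13R)-6-(tert-butyldimethylsilyloxy)labda-6,11-dien-15-oate, via phosphorus ylide 16 (not isolated)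
Conditions: 15, NaHMDS, THF, −78 → 0 °C; then 12, −78 °C → rt
Reagents that add atoms: none
Why: Wittig olefination of the hindered aldehyde by the non-stabilised ylide should form C11=C12 (geometry irrelevant), the phosphonium α-CH2 being more acidic than the ester α-CH2 and C13 carrying no acidic hydrogen.

Step 11
Reactants: 17 methyl (11Z,13R)-6-(tert-butyldimethylsilyloxy)labda-6,11-dien-15-oate
Product: 18 methyl (13S)-6-(tert-butyldimethylsilyloxy)labd-6-en-15-oate (5α-H; 8β-CH3; 9β side chain; 10β-CH3)
Conditions: H2 (1 atm), Pt/C, EtOAc, rt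
Reagents that add atoms: none
Why: Heterogeneous hydrogenation should saturate the disubstituted C11=C12 bond well before the hindered trisubstituted silyl enol ether, and platinum is chosen over palladium to suppress double-bond migration toward the allylic C13 stereocenter.

Step 12
Reactants: 18 methyl (13S)-6-(tert-butyldimethylsilyloxy)labd-6-en-15-oate
Product: 19 methyl (13S)-6-oxolabd-7-en-15-oate
Conditions: Pd(OAc)2 (1.1 equiv), MeCN, 40 °C
Reagents that add atoms: none
Why: In the Saegusa–Ito oxidation the palladium enolate bound at C7 on the α face should undergo syn β-hydride elimination of the α-oriented H-8, the only β-hydrogen, to give the 7-en-6-one.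

Step 13
Reactants: 19 methyl (13S)-6-oxolabd-7-en-15-oate
Product: 20 methyl (13S)-6β-hydroxylabd-7-en-15-oate
Conditions: NaBH4, CeCl3·7H2O, MeOH, −40 °C
Reagents that add atoms: none
Why: Luche 1,2-reduction should deliver hydride to C6 from the α face, opposite the syn-axial C10 and C4β methyl groups, giving the axial 6β-alcohol and leaving the ester alone.

Step 14
Reactants: 20 methyl (13S)-6β-hydroxylabd-7-en-15-oate
Product: 21 methyl (13S)-6β-acetoxylabd-7-en-15-oate
Conditions: Ac2O, DMAP, pyridine, 40 °C
Reagents that add atoms: acetic anhydride, CC(=O)OC(C)=O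
Why: DMAP-catalysed acetylation of the secondary allylic alcohol is done at this stage because C8 is still sp2 and the 6β-hydroxyl is less crowded than it would be after hydration.

Step 15
Reactants: 21 methyl (13S)-6β-acetoxylabd-7-en-15-oate
Product: 22 methyl (13S)-6β-acetoxy-8α-hydroxylabdan-15-oate (target)
Conditions: Co(acac)2 (cat.), PhSiH3, O2 (1 atm), i-PrOH, rt
Reagents that add atoms: dioxygen, O=O
Why: In the Mukaiyama hydration, hydrogen-atom transfer from a cobalt hydride to C7 gives the tertiary C8 radical (Markovnikov), which should be trapped by O2 on the α face because the β face is blocked by the axial C10 methyl and 6β-acetoxy groups, and the peroxide is reduced by the silane to the 8α-alcohol with C17 ending axial (β).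

**Compound list**
1 | (E)-geranic acid [(2E)-3,7-dimethylocta-2,6-dienoic acid] | CC(C)=CCC/C(C)=C/C(=O)O | starting material
2 | (S)-4-benzyl-1,3-oxazolidin-2-one | O=C1N[C@@H](Cc2ccccc2)CO1 | starting material
3 | geranic pivalic anhydride | CC(C)=CCC/C(C)=C/C(=O)OC(=O)C(C)(C)C | intermediate
4 | (S)-4-benzyl-3-[(2E)-3,7-dimethylocta-2,6-dienoyl]-1,3-oxazolidin-2-one | CC(C)=CCC/C(C)=C/C(=O)N1[C@@H](Cc2ccccc2)COC1=O | intermediate
5 | (E)-pent-3-en-2-one | C/C=C/C(C)=O | starting material
6 | (3E)-2-(trimethylsilyloxy)penta-1,3-diene | C/C=C/C(=C)O[Si](C)(C)C | intermediate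
7 | (S)-4-benzyl-3-[(2E)-7-chloro-3,7-dimethyloct-2-enoyl]-1,3-oxazolidin-2-one | CC(C)(Cl)CCC/C(C)=C/C(=O)N1[C@@H](Cc2ccccc2)COC1=O | intermediate
8 | (S)-4-benzyl-3-[(2E,10E)-3,7,7-trimethyl-9-oxododeca-2,10-dienoyl]-1,3-oxazolidin-2-one | C/C=C/C(=O)CC(C)(C)CCC/C(C)=C/C(=O)N1[C@@H](Cc2ccccc2)COC1=O | intermediate
9 | (S)-4-benzyl-3-[(2E,8Z,10E)-9-(tert-butyldimethylsilyloxy)-3,7,7-trimethyldodeca-2,8,10-trienoyl]-1,3-oxazolidin-2-one | C/C=C/C(O[Si](C)(C)C(C)(C)C)=C/C(C)(C)CCC/C(C)=C/C(=O)N1[C@@H](Cc2ccccc2)COC1=O | intermediate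
10 | (S)-4-benzyl-3-[6-(tert-butyldimethylsilyloxy)drim-6-en-11-oyl]-1,3-oxazolidin-2-one (5α-H; 8β-CH3; 9β-acyl; 10β-CH3) | O=C(N1[C@@H](Cc2ccccc2)COC1=O)[C@@H]3[C@@]4(C)CCCC(C)(C)[C@@H]4C(O[Si](C)(C)C(C)(C)C)=C[C@@H]3C | intermediate
11 | 6-(tert-butyldimethylsilyloxy)drim-6-en-11-ol | OC[C@@H]1[C@@]2(C)CCCC(C)(C)[C@@H]2C(O[Si](C)(C)C(C)(C)C)=C[C@@H]1C | intermediate
12 | 6-(tert-butyldimethylsilyloxy)drim-6-en-11-al | O=C[C@@H]1[C@@]2(C)CCCC(C)(C)[C@@H]2C(O[Si](C)(C)C(C)(C)C)=C[C@@H]1C | intermediate
13 | (3S)-5-methoxy-3-methyl-5-oxopentanoic acid | COC(=O)C[C@@H](C)CC(=O)O | starting material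
14 | methyl (3R)-4-bromo-3-methylbutanoate | COC(=O)C[C@@H](C)CBr | intermediate
15 | [(2R)-4-methoxy-2-methyl-4-oxobutyl]triphenylphosphonium bromide | COC(=O)C[C@@H](C)C[P+](c1ccccc1)(c1ccccc1)c1ccccc1.[Br-] | intermediate
16 | methyl (3R)-3-methyl-4-(triphenyl-λ5-phosphanylidene)butanoate (phosphorus ylide) | COC(=O)C[C@@H](C)C=P(c1ccccc1)(c1ccccc1)c1ccccc1 | intermediate
17 | methyl (11Z,13R)-6-(tert-butyldimethylsilyloxy)labda-6,11-dien-15-oate | COC(=O)C[C@@H](C)/C=C\[C@@H]1[C@@]2(C)CCCC(C)(C)[C@@H]2C(O[Si](C)(C)C(C)(C)C)=C[C@@H]1C | intermediate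
18 | methyl (13S)-6-(tert-butyldimethylsilyloxy)labd-6-en-15-oate | COC(=O)C[C@@H](C)CC[C@@H]1[C@@]2(C)CCCC(C)(C)[C@@H]2C(O[Si](C)(C)C(C)(C)C)=C[C@@H]1C | intermediate
19 | methyl (13S)-6-oxolabd-7-en-15-oate | COC(=O)C[C@@H](C)CC[C@@H]1[C@@]2(C)CCCC(C)(C)[C@@H]2C(=O)C=C1C | intermediate
20 | methyl (13S)-6β-hydroxylabd-7-en-15-oate | COC(=O)C[C@@H](C)CC[C@@H]1[C@@]2(C)CCCC(C)(C)[C@@H]2[C@H](O)C=C1C | intermediate
21 | methyl (13S)-6β-acetoxylabd-7-en-15-oate | COC(=O)C[C@@H](C)CC[C@@H]1[C@@]2(C)CCCC(C)(C)[C@@H]2[C@H](OC(C)=O)C=C1C | intermediate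
22 | methyl (13S)-6β-acetoxy-8α-hydroxylabdan-15-oate | COC(=O)C[C@@H](C)CC[C@@H]1[C@@]2(C)CCCC(C)(C)[C@@H]2[C@H](OC(C)=O)C[C@@]1(C)O | target

**Step count**
Total: 15 steps. Longest linear sequence: 12 steps (steps 1, 3, 4, 5, 6, 7, 10, 11, 12, 13, 14, 15, from geranic acid).

**Steps most likely to fail**

Step 5. The β,β-disubstituted enoyl unit may react too slowly as the 2π partner. The Lewis acid could then strip the silyl group, or the reaction could stop after the first C5–C10 bond, and endo or facial selectivity could erode at the higher temperature then needed. The fallback is an anionic double Michael reaction and sets out from 8. LiHMDS in THF at −78 → −20 °C should remove the α′ proton at C5; the dienolate adds to C10 of the lithium-chelated enoyl imide, and the imide enolate so formed closes onto C8 of the enone. The same auxiliary shields the same face. Protonation gives (S)-4-benzyl-3-(6-oxodriman-11-oyl)-1,3-oxazolidin-2-one F1. Soft enolisation of F1 toward C7 (TBSOTf, Et3N, CH2Cl2) returns to the route at 10.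

Step 3. The bidentate imide may sequester TiCl4 and slow the ionisation, so that loss of HCl from the tertiary chloride or Lewis acid-induced oligomerisation of the dienol ether outruns C–C bond formation. The fallback moves the alkylation in front of the auxiliary and sets out from 1. MeI/K2CO3 in DMF gives methyl (E)-geranate F2. HCl in CH2Cl2 gives methyl (2E)-7-chloro-3,7-dimethyloct-2-enoate F3. Reaction of F3 with 6 and TiCl4 at −78 °C gives methyl (2E,10E)-3,7,7-trimethyl-9-oxododeca-2,10-dienoate F4. Me3SnOH in 1,2-dichloroethane at 80 °C cleaves the ester to (2E,10E)-3,7,7-trimethyl-9-oxododeca-2,10-dienoic acid F5. PivCl/Et3N converts F5 into its pivalic mixed anhydride F6, which acylates 2 (LiCl, THF) and returns to the route at 8.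

Step 15. Oxygen capture by the planar C8 radical may show poor facial selectivity, or the radical may be reduced by the silane (net hydrogenation) instead of oxygenated. The fallback installs the C8 oxygen by ionic chemistry and sets out from 19. Weitz–Scheffer epoxidation (t-BuOOH, DBU, CH2Cl2) on the α face should give methyl (13S)-7α,8α-epoxy-6-oxolabdan-15-oate F7. SmI2 in THF/MeOH at −78 °C cleaves the C7–O bond to give methyl (13S)-8α-hydroxy-6-oxolabdan-15-oate F8. NaBH4 in MeOH at 0 °C reduces C6 from the α face to give methyl (13S)-6β,8α-dihydroxylabdan-15-oate F9. Acetylation of the secondary hydroxyl (Ac2O, DMAP, pyridine, 50 °C) returns to the route at 22.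

Further compounds
F1 | step 5 | (S)-4-benzyl-3-(6-oxodriman-11-oyl)-1,3-oxazolidin-2-one (5α-H; 8β-CH3; 9β-acyl; 10β-CH3) | O=C(N1[C@@H](Cc2ccccc2)COC1=O)[C@@H]3[C@@]4(C)CCCC(C)(C)[C@@H]4C(=O)C[C@@H]3C
F2 | step 3 | methyl (E)-geranate | COC(=O)/C=C(\C)CCC=C(C)C
F3 | step 3 | methyl (2E)-7-chloro-3,7-dimethyloct-2-enoate | COC(=O)/C=C(\C)CCCC(C)(C)Cl
F4 | step 3 | methyl (2E,10E)-3,7,7-trimethyl-9-oxododeca-2,10-dienoate | COC(=O)/C=C(\C)CCCC(C)(C)CC(=O)/C=C/C
F5 | step 3 | (2E,10E)-3,7,7-trimethyl-9-oxododeca-2,10-dienoic acid | OC(=O)/C=C(\C)CCCC(C)(C)CC(=O)/C=C/C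
F6 | step 3 | pivalic mixed anhydride of F5 | CC(C)(C)C(=O)OC(=O)/C=C(\C)CCCC(C)(C)CC(=O)/C=C/C
F7 | step 15 | methyl (13S)-7α,8α-epoxy-6-oxolabdan-15-oate | COC(=O)C[C@@H](C)CC[C@@H]1[C@@]2(C)CCCC(C)(C)[C@@H]2C(=O)[C@H]3O[C@@]13C
F8 | step 15 | methyl (13S)-8α-hydroxy-6-oxolabdan-15-oate | COC(=O)C[C@@H](C)CC[C@@H]1[C@@]2(C)CCCC(C)(C)[C@@H]2C(=O)C[C@@]1(C)O
F9 | step 15 | methyl (13S)-6β,8α-dihydroxylabdan-15-oate | COC(=O)C[C@@H](C)CC[C@@H]1[C@@]2(C)CCCC(C)(C)[C@@H]2[C@H](O)C[C@@]1(C)O
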